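**Retrosynthetic overview**

1. Locants: C1 is the ring CH bearing the isopropenyl group (C15, with C16 its =CH2); the ring runs C2–C14 through C4 (Me), C5 (OAc), C8 (Me), C10 (C=O), C12 (Me), C13 (OAc); C14 is the ring CH2 between C13 and C1. The target is read as (1S,4R,5S,8S,12R,13R).
2. Enabling feature: the array O–C13–C14H2–C1H–C15(CH3)=C16H2 (an oxygenated ring carbon two bonds from a ring carbon that carries a 1-methylvinyl group) is a Claisen retron. The 14-membered carbocycle 22 is therefore traced back to the 16-membered 2-methylene oxacycle 21 (C14 exocyclic on C13; O–C16H2–C15(Me)=C1 in the ring). A [3,3] ring contraction 16 → 14 forms C14–C1, sets C1, and releases the isopropenyl group and the C13 carbonyl.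
3. 21 comes from macrolactone 20 (Petasis methylenation), which is closed at the C13 ester bond from seco acid 18 (Yamaguchi). After the key step: CBS reduction at C13, desilylation, diacetylation, ketal hydrolysis.
4. 18 comes from B-alkyl Suzuki coupling (C1–C2) of (E)-vinyl iodide 15 with alkene 12. C4/C5 are set by Brown anti-crotylation of aldehyde 9. C10–C11 is made by Pd-catalysed acylation of the Roche-ester zinc homoenolate 5 (C12) with (S)-citronelloyl chloride 4 (C8).
5. Ring order: dioxolane (C10 mask), 16-membered lactone, 16-membered enol ether, 14-membered carbocycle.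

Key step: step 12

Remark: (S)-citronellic acid is taken as a stock chemical; Pinnick oxidation of (S)-citronellal would supply it otherwise.

**Route**

Step 1
Reactants: 1 methyl (R)-3-hydroxy-2-methylpropanoate
Product: 2 methyl (S)-3-iodo-2-methylpropanoate
Conditions: I2, PPh3, imidazole, CH2Cl2, 0 °C → rt
Reagents that add atoms: iodine, II
Why: Appel-type iodination replaces the activated primary oxygen by SN2 at CH2, so the α-stereocenter is untouched (the descriptor changes only because CH2I outranks the ester).

Step 2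
Reactants: 3 (S)-citronellic acid [(S)-3,7-dimethyloct-6-enoic acid]; 2 methyl (S)-3-iodo-2-methylpropanoate
Product: 6 methyl (2R,6S)-2,6,10-trimethyl-4-oxoundec-9-enoate, via (S)-citronelloyl chloride 4 (not isolated), via organozinc iodide 5 (not isolated)
Conditions: 3, (COCl)2, DMF (cat.), CH2Cl2, 0 °C → rt, evaporate; separately 2, Zn dust (TMSCl/BrCH2CH2Br-activated), THF, 35 °C; then Pd(PPh3)4 (5 mol%), 4, THF, 0 °C → rt
Reagents that add atoms: none
Why: Zinc insertion into the primary C–I bond gives an ester homoenolate whose stereocenter is not the metalated carbon, and Pd-catalysed Negishi-type acylation with the acid chloride should form C10–C11 and stop at the γ-keto ester, joining the C8 and C12 centers from the two chiral-pool pieces.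

Step 3
Reactants: 6 methyl (2R,6S)-2,6,10-trimethyl-4-oxoundec-9-enoate
Product: 7 methyl (R)-3-{2-[(S)-2,6-dimethylhept-5-en-1-yl]-1,3-dioxolan-2-yl}-2-methylpropanoate
Conditions: (TMSOCH2)2, TMSOTf (5 mol%), CH2Cl2, −78 → −20 °C; pyridine quench
Reagents that add atoms: 1,2-bis(trimethylsilyloxy)ethane, C[Si](C)(C)OCCO[Si](C)(C)C
Why: Noyori ketalization masks the C10 ketone under aprotic low-temperature conditions that should leave the ester, the trisubstituted alkene and the C12 center unchanged, so that the later methylenation meets only one carbonyl group.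

Step 4
Reactants: 7 dioxolane ester
Product: 9 methyl (R)-2-methyl-3-{2-[(S)-2-methyl-5-oxopentyl]-1,3-dioxolan-2-yl}propanoate, via ozonide 8 (not isolated)
Conditions: O3, CH2Cl2, −78 °C; then PPh3, −78 °C → rt
Reagents that add atoms: ozone, [O-][O+]=O
Why: Ozonolysis with reductive work-up cleaves the only alkene to the C5 aldehyde, while ketal and ester are inert to ozone.

Step 5
Reactants: 9 C5 aldehyde
Product: 11 methyl (R)-3-{2-[(2S,5S,6R)-5-hydroxy-2,6-dimethyloct-7-en-1-yl]-1,3-dioxolan-2-yl}-2-methylpropanoate (cembrane locants 4R,5S,8S,12R), via O-boryl adduct 10 (not isolated)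
Conditions: trans-2-butene, KOt-Bu, n-BuLi, THF, −78 → −45 °C; (+)-Ipc2BOMe [from (−)-α-pinene], −78 °C; BF3·OEt2; 9, −78 °C; then pH 7 buffer, 30% H2O2, 0 °C → rt
Reagents that add atoms: (E)-crotylbis(isopinocampheyl)borane, formed in the flask from trans-2-butene and (+)-Ipc2BOMe, C/C=C/CB([C@H]1C[C@H]2C[C@H](C2(C)C)[C@@H]1C)[C@H]1C[C@H]2C[C@H](C2(C)C)[C@@H]1C
Why: Brown crotylboration through a closed chair transition state should give the 4,5-anti relationship from the (E)-crotyl unit, and the isopinocampheyl ligands of the (+)-series should direct attack to the Re face of the aldehyde, setting C5 as S and C4 as R; the buffered oxidative work-up spares the methyl ester.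

Step 6
Reactants: 11 homoallylic alcohol
Product: 12 tert-butyldimethylsilyl ether of 11 (C5–OTBS)
Conditions: TBSCl, imidazole, DMAP (cat.), DMF, rt → 40 °C
Reagents that add atoms: tert-butyldimethylsilyl chloride, CC(C)(C)[Si](C)(C)Cl
Why: Silylation of the secondary alcohol under neutral conditions gives an oxygen protecting group that, unlike an acetate, will not react with the titanium methylidene used later.

Step 7
Reactants: 13 propargyl alcohol
Product: 15 (E)-3-iodo-2-methylprop-2-en-1-ol, via alkenylalane 14 (not isolated)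
Conditions: AlMe3 (3 equiv), Cp2ZrCl2 (0.25 equiv), CH2Cl2, 0 °C → rt; then I2, THF, −30 → 0 °C; aq. K2CO3
Reagents that add atoms: trimethylaluminium, C[Al](C)C; iodine, II
Why: Negishi zirconium-catalysed carboalumination adds methyl and aluminium syn across the alkyne with aluminium at the terminus, and iodinolysis with retention should give the (E)-vinyl iodide.

Step 8
Reactants: 12 silyl ether alkene; 15 (E)-3-iodo-2-methylprop-2-en-1-ol
Product: 17 methyl ester of the (E)-allylic alcohol: HOCH2–C(CH3)=CH–CH2CH2–CH(CH3)–CH(OTBS)–CH2CH2–CH(CH3)–CH2–C(OCH2CH2O)–CH2–CH(CH3)–CO2Me, (4R,5S,8S,12R), via B-alkyl-9-BBN 16 (not isolated)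
Conditions: 9-BBN, THF, 0 °C → rt; then 15, Pd(dppf)Cl2, AsPh3, Cs2CO3, DMF/H2O, rt
Reagents that add atoms: none
Why: Anti-Markovnikov hydroboration of the terminal vinyl group followed by B-alkyl Suzuki–Miyaura coupling, which retains the geometry of the vinyl iodide, should form C1–C2 and install the (E)-trisubstituted allylic alcohol; the methyl ester and the free hydroxyl are tolerated.

Step 9
Reactants: 17 allylic alcohol methyl ester
Product: 18 seco acid (C13 carboxylic acid, C16 primary allylic alcohol)
Conditions: LiOH·H2O, THF/MeOH/H2O, rt; then 1 M HCl to pH 4, 0 °C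
Reagents that add atoms: lithium hydroxide, [Li+].[OH-]
Why: Saponification of the methyl ester at room temperature should not epimerize the simple α-methyl center, and the TBS ether and dioxolane survive the brief mildly acidic work-up.

Step 10
Reactants: 18 seco acid
Product: 20 16-membered (E)-macrolactone (ring: C13(=O)–O–C16H2–C15(CH3)=C1H–C2…C12; 5-OTBS; 10,10-ethylenedioxy; 4R,5S,8S,12R), via mixed anhydride 19 (not isolated)
Conditions: 2,4,6-Cl3C6H2COCl, Et3N, THF, rt; then slow addition to DMAP, toluene (1 mM), 80 °C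
Reagents that add atoms: none
Why: Yamaguchi macrolactonization of an unhindered primary allylic alcohol onto the activated acid at high dilution should close the strain-free 16-membered ring.

Step 11
Reactants: 20 macrolactone
Product: 21 16-membered 2-methylene oxacycle (exocyclic C13=C14H2 enol ether; otherwise as 20)
Conditions: Cp2TiMe2 (3 equiv), toluene/THF, 65 °C, dark; filtration through basic Al2O3 (1% Et3N)
Reagents that add atoms: dimethyltitanocene, [CH3-].[CH3-].[Ti+4].c1cc[cH-]c1.c1cc[cH-]c1
Why: Petasis methylenation (thermally formed Cp2Ti=CH2, [2+2] addition and cycloreversion) converts the only carbonyl group into the exocyclic enol ether under non-acidic conditions that should keep C12 and the position of the double bond intact, at a temperature below the onset of the rearrangement.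

Step 12
Reactants: 21 16-membered 2-methylene oxacycle
Product: 22 (1S,4R,5S,8S,12R)-5-(tert-butyldimethylsilyloxy)-10,10-ethylenedioxy-1-isopropenyl-4,8,12-trimethylcyclotetradecan-13-one
Conditions: o-xylene (5 mM), 2,6-di-tert-butyl-4-methylpyridine (10 mol%), 140 °C, sealed tube, base-washed glass
Reagents that add atoms: none
Why: A concerted [3,3]-sigmatropic (Claisen) rearrangement of the allyl vinyl ether C14H2=C13–O–C16H2–C15(CH3)=C1H embedded in the 16-membered ring breaks O–C16 while C14–C1 forms, giving the C13 ketone, the C14 methylene, the C1 stereocenter and the isopropenyl group (C16 becomes its =CH2) in one event. The closest known reaction types are the thermal Claisen rearrangement of lactone-derived 2-methylene oxacycles and the ring contraction of macrolide ketene acetals to carbocycles. The 14-membered carbocycle is closed by ring contraction: the six-membered chair array is fused across C13 and C1, so O, C16 and C15 leave the ring and C14 enters it (16 → 14), with the eleven-carbon tether C2–C12 spanning two pseudo-equatorial positions without strain. C1 is controlled by the (E)-alkene geometry (C2 pseudo-equatorial in the chair) together with the C12 stereocenter on the enol ether carbon: in the chair that leads to 1S the C12–H, not the C12 methyl, faces the allyl unit while C11 leaves toward C14 and on to C2, whereas the chair that leads to 1R would turn the C12 methyl over the O–C16 bond; this is a conformational argument, not a certainty, and is treated as the main risk below. The step needs the [3,3] shift to win over acid-catalysed migration of the exocyclic double bond into the ring or hydrolysis, and chair over boat; the hindered base, the absence of Lewis acids and the unstrained chair should secure this, and the silyl ether and dioxolane are thermally inert.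

Step 13
Reactants: 22 cyclotetradecanone
Product: 24 (1S,4R,5S,8S,12R,13R)-13-alcohol (C5–OTBS, C10 dioxolane), via catechol borate 23 (not isolated)
Conditions: (S)-Me-CBS (0.5 equiv), catecholborane (2 equiv), toluene, −78 → −40 °C; then MeOH, aq. NaHCO3
Reagents that add atoms: none
Why: CBS reduction under reagent control: the (S)-oxazaborolidine should bind the ketone with the α-branched C12 arm as the large substituent and deliver hydride to the face that gives 13R (12,13-syn); this is against the acyclic Felkin–Anh preference, and catecholborane at low temperature leaves the isopropenyl group alone.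

Step 14
Reactants: 24 13-alcohol
Product: 25 (1S,4R,5S,8S,12R,13R)-5,13-diol (C10 dioxolane)
Conditions: TBAF, THF, rt → 40 °C; H2O
Reagents that add atoms: none
Why: Fluoride-induced desilylation frees the C5 hydroxyl while the ketal stays in place, which prevents hemiketal formation between the C13 hydroxyl and a C10 ketone.

Step 15
Reactants: 25 diol
Product: 26 (1S,4R,5S,8S,12R,13R)-5,13-diacetate (C10 dioxolane)
Conditions: Ac2O, DMAP (cat.), pyridine, CH2Cl2, rt
Reagents that add atoms: acetic anhydride, CC(=O)OC(C)=O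
Why: DMAP-catalysed acetylation should esterify both secondary alcohols with retention at C5 and C13.

Step 16
Reactants: 26 diacetate ketal
Product: 27 target, (1S,4R,5S,8S,12R,13R)-5,13-diacetoxy-1-isopropenyl-4,8,12-trimethylcyclotetradecan-10-one
Conditions: 2 M HCl, THF, 0 °C → rt
Reagents that add atoms: water, O
Why: Acid hydrolysis of the dioxolane should release the C10 ketone; the acetates and the isopropenyl group tolerate dilute acid at room temperature, and no acetoxy group is β to the new ketone, so elimination is not possible.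

**Compound list**

1 | methyl (R)-3-hydroxy-2-methylpropanoate | OC[C@@H](C)C(=O)OC | starting material
2 | methyl (S)-3-iodo-2-methylpropanoate | IC[C@@H](C)C(=O)OC | intermediate
3 | (S)-citronellic acid | CC(C)=CCC[C@H](C)CC(=O)O | starting material
4 | (S)-citronelloyl chloride | CC(C)=CCC[C@H](C)CC(=O)Cl | intermediate
5 | [(S)-3-methoxy-2-methyl-3-oxopropyl]zinc iodide | I[Zn]C[C@@H](C)C(=O)OC | intermediate
6 | methyl (2R,6S)-2,6,10-trimethyl-4-oxoundec-9-enoate | CC(C)=CCC[C@H](C)CC(=O)C[C@@H](C)C(=O)OC | intermediate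
7 | methyl (R)-3-{2-[(S)-2,6-dimethylhept-5-en-1-yl]-1,3-dioxolan-2-yl}-2-methylpropanoate | CC(C)=CCC[C@H](C)CC1(C[C@@H](C)C(=O)OC)OCCO1 | intermediate
8 | ozonide (3,3-dimethyl-1,2,4-trioxolane) of 7 | CC1(C)OOC(CC[C@H](C)CC2(C[C@@H](C)C(=O)OC)OCCO2)O1 | intermediate
9 | methyl (R)-2-methyl-3-{2-[(S)-2-methyl-5-oxopentyl]-1,3-dioxolan-2-yl}propanoate | O=CCC[C@H](C)CC1(C[C@@H](C)C(=O)OC)OCCO1 | intermediate
10 | O-[bis(isopinocampheyl)boryl] derivative of 11 | C=C[C@@H](C)[C@@H](OB([C@H]2C[C@H]3C[C@H](C3(C)C)[C@@H]2C)[C@H]2C[C@H]3C[C@H](C3(C)C)[C@@H]2C)CC[C@H](C)CC1(C[C@@H](C)C(=O)OC)OCCO1 | intermediate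
11 | methyl (R)-3-{2-[(2S,5S,6R)-5-hydroxy-2,6-dimethyloct-7-en-1-yl]-1,3-dioxolan-2-yl}-2-methylpropanoate | C=C[C@@H](C)[C@@H](O)CC[C@H](C)CC1(C[C@@H](C)C(=O)OC)OCCO1 | intermediate
12 | tert-butyldimethylsilyl ether of 11 | C=C[C@@H](C)[C@@H](O[Si](C)(C)C(C)(C)C)CC[C@H](C)CC1(C[C@@H](C)C(=O)OC)OCCO1 | intermediate
13 | propargyl alcohol | C#CCO | starting material
14 | (E)-alkenylalane, dimethylaluminium alkoxide of (E)-3-(dimethylalumanyl)-2-methylprop-2-en-1-ol | C[Al](C)OC/C(C)=C/[Al](C)C | intermediate
15 | (E)-3-iodo-2-methylprop-2-en-1-ol | OC/C(C)=C/I | intermediate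
16 | B-alkyl-9-borabicyclo[3.3.1]nonane from 12 (boron on C2) | B1(CC[C@@H](C)[C@@H](O[Si](C)(C)C(C)(C)C)CC[C@H](C)CC3(C[C@@H](C)C(=O)OC)OCCO3)C2CCCC1CCC2 | intermediate
17 | (E)-allylic alcohol methyl ester (4R,5S,8S,12R) | OC/C(C)=C/CC[C@@H](C)[C@@H](O[Si](C)(C)C(C)(C)C)CC[C@H](C)CC1(C[C@@H](C)C(=O)OC)OCCO1 | intermediate
18 | seco acid (4R,5S,8S,12R) | OC/C(C)=C/CC[C@@H](C)[C@@H](O[Si](C)(C)C(C)(C)C)CC[C@H](C)CC1(C[C@@H](C)C(=O)O)OCCO1 | intermediate
19 | mixed 2,4,6-trichlorobenzoic anhydride of 18 | OC/C(C)=C/CC[C@@H](C)[C@@H](O[Si](C)(C)C(C)(C)C)CC[C@H](C)CC1(C[C@@H](C)C(=O)OC(=O)c2c(Cl)cc(Cl)cc2Cl)OCCO1 | intermediate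
20 | 16-membered (E)-macrolactone (4R,5S,8S,12R) | O1C/C(C)=C/CC[C@@H](C)[C@@H](O[Si](C)(C)C(C)(C)C)CC[C@H](C)CC2(C[C@@H](C)C1=O)OCCO2 | intermediate
21 | 16-membered 2-methylene oxacycle (exocyclic enol ether of 20) | O1C/C(C)=C/CC[C@@H](C)[C@@H](O[Si](C)(C)C(C)(C)C)CC[C@H](C)CC2(C[C@@H](C)C1=C)OCCO2 | intermediate
22 | (1S,4R,5S,8S,12R)-5-(tert-butyldimethylsilyloxy)-10,10-ethylenedioxy-1-isopropenyl-4,8,12-trimethylcyclotetradecan-13-one | C=C(C)[C@H]1CC[C@@H](C)[C@@H](O[Si](C)(C)C(C)(C)C)CC[C@H](C)CC2(OCCO2)C[C@@H](C)C(=O)C1 | intermediate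
23 | catechol borate of 24 | C=C(C)[C@H]1CC[C@@H](C)[C@@H](O[Si](C)(C)C(C)(C)C)CC[C@H](C)CC2(OCCO2)C[C@@H](C)[C@H](OB3Oc4ccccc4O3)C1 | intermediate
24 | (1S,4R,5S,8S,12R,13R)-13-alcohol (5-OTBS, 10-dioxolane) | C=C(C)[C@H]1CC[C@@H](C)[C@@H](O[Si](C)(C)C(C)(C)C)CC[C@H](C)CC2(OCCO2)C[C@@H](C)[C@H](O)C1 | intermediate
25 | (1S,4R,5S,8S,12R,13R)-5,13-diol (10-dioxolane) | C=C(C)[C@H]1CC[C@@H](C)[C@@H](O)CC[C@H](C)CC2(OCCO2)C[C@@H](C)[C@H](O)C1 | intermediate
26 | (1S,4R,5S,8S,12R,13R)-5,13-diacetate (10-dioxolane) | C=C(C)[C@H]1CC[C@@H](C)[C@@H](OC(C)=O)CC[C@H](C)CC2(OCCO2)C[C@@H](C)[C@H](OC(C)=O)C1 | intermediate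
27 | CNP0328624.1, (1S,4R,5S,8S,12R,13R)-5,13-diacetoxy-1-isopropenyl-4,8,12-trimethylcyclotetradecan-10-one | C=C(C)[C@H]1CC[C@@H](C)[C@@H](OC(C)=O)CC[C@H](C)CC(=O)C[C@@H](C)[C@H](OC(C)=O)C1 | target

**Step count and risks**

Total step count: 16. Longest linear sequence: 15 steps (steps 1–6 and 8–16, from 1); step 7 is a one-step side branch.

Steps most likely to fail:

1. Step 12. What may go wrong: bonding of C14 to the opposite face of C1 (the chair of opposite sense), or poor discrimination between the two chairs, so that the C1 epimer forms in quantity. Fallback (change of precursor geometry, same chair): the sense of the chair is dictated locally by C12, so moving C2 from the pseudo-equatorial to the pseudo-axial position inverts the configuration that this chair delivers at C1. The fallback sets out from 12 and 13. Copper-catalysed anti-carbomagnesiation of 13 (MeMgBr, CuI, THF) would give the cyclic alkenylmagnesium alkoxide F1, and iodination would give (Z)-3-iodo-2-methylprop-2-en-1-ol F2. Hydroboration of 12 (via 16) and Suzuki coupling with F2 would give the (Z)-allylic alcohol methyl ester F3, LiOH the (Z)-seco acid F4, and Yamaguchi conditions, through the mixed anhydride F5, the (Z)-macrolactone F6. Petasis methylenation would give the (Z)-configured 2-methylene oxacycle F7, whose thermolysis under the step 12 conditions should give 22, where the route is rejoined.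

2. Step 13. What may go wrong: hydride delivery governed by the substrate (Felkin–Anh preference at C12 and the ring conformation) against the catalyst, giving mainly the C13 epimer. Fallback (use the substrate bias, then invert): setting out from 22, L-Selectride in THF at −78 °C should give the (13S)-alcohol F8. Mitsunobu inversion (4-nitrobenzoic acid, PPh3, DIAD, toluene) would give the (13R)-4-nitrobenzoate F9, and methanolysis (K2CO3, MeOH) returns to 24.

3. Step 11. What may go wrong: incomplete methylenation of the α-branched lactone carbonyl, and loss of the enol ether during isolation by hydrolysis or migration of the double bond into the ring. Fallback (decarboxylative [3,3] ring contraction without an enol ether): setting out from 20, addition of the lithium enolate of tert-butyl acetate (LDA, THF, −78 → −20 °C) would open the lactone to the hydroxy β-keto tert-butyl ester F10. Heating at high dilution in xylene would expel tert-butanol to give the acylketene F11, which the allylic alcohol traps to the 18-membered β-keto lactone F12. Carroll rearrangement (diphenyl ether, 180 °C, or LDA, THF, reflux) would form the same C14–C1 bond and give the β-keto acid F13, which loses CO2 to arrive at 22. The face selectivity at C1 would still have to be established for this variant.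

Further compounds
F1 | step 12 | cyclic alkenylmagnesium alkoxide (4-methyl-2,5-dihydro-1,2-oxamagnesole) | CC1=C[Mg]OC1
F2 | step 12 | (Z)-3-iodo-2-methylprop-2-en-1-ol | OC/C(C)=C\I
F3 | step 12 | (Z)-allylic alcohol methyl ester (Z isomer of 17) | OC/C(C)=C\CC[C@@H](C)[C@@H](O[Si](C)(C)C(C)(C)C)CC[C@H](C)CC1(C[C@@H](C)C(=O)OC)OCCO1
F4 | step 12 | (Z)-seco acid (Z isomer of 18) | OC/C(C)=C\CC[C@@H](C)[C@@H](O[Si](C)(C)C(C)(C)C)CC[C@H](C)CC1(C[C@@H](C)C(=O)O)OCCO1
F5 | step 12 | mixed 2,4,6-trichlorobenzoic anhydride of F4 | OC/C(C)=C\CC[C@@H](C)[C@@H](O[Si](C)(C)C(C)(C)C)CC[C@H](C)CC1(C[C@@H](C)C(=O)OC(=O)c2c(Cl)cc(Cl)cc2Cl)OCCO1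
F6 | step 12 | 16-membered (Z)-macrolactone (Z isomer of 20) | O1C/C(C)=C\CC[C@@H](C)[C@@H](O[Si](C)(C)C(C)(C)C)CC[C@H](C)CC2(C[C@@H](C)C1=O)OCCO2
F7 | step 12 | (Z)-configured 16-membered 2-methylene oxacycle (Z isomer of 21) | O1C/C(C)=C\CC[C@@H](C)[C@@H](O[Si](C)(C)C(C)(C)C)CC[C@H](C)CC2(C[C@@H](C)C1=C)OCCO2
F8 | step 13 | (1S,4R,5S,8S,12R,13S)-13-alcohol (C13 epimer of 24) | C=C(C)[C@H]1CC[C@@H](C)[C@@H](O[Si](C)(C)C(C)(C)C)CC[C@H](C)CC2(OCCO2)C[C@@H](C)[C@@H](O)C1
F9 | step 13 | (13R)-4-nitrobenzoate of 24 | C=C(C)[C@H]1CC[C@@H](C)[C@@H](O[Si](C)(C)C(C)(C)C)CC[C@H](C)CC2(OCCO2)C[C@@H](C)[C@H](OC(=O)c3ccc(cc3)[N+](=O)[O-])C1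
F10 | step 11 | hydroxy β-keto tert-butyl ester (ring-opened 20 with C14 and a tert-butyl ester carbon added) | OC/C(C)=C/CC[C@@H](C)[C@@H](O[Si](C)(C)C(C)(C)C)CC[C@H](C)CC1(C[C@@H](C)C(=O)CC(=O)OC(C)(C)C)OCCO1
F11 | step 11 | acylketene from F10 | OC/C(C)=C/CC[C@@H](C)[C@@H](O[Si](C)(C)C(C)(C)C)CC[C@H](C)CC1(C[C@@H](C)C(=O)C=C=O)OCCO1
F12 | step 11 | 18-membered β-keto macrolactone | O1C/C(C)=C/CC[C@@H](C)[C@@H](O[Si](C)(C)C(C)(C)C)CC[C@H](C)CC2(C[C@@H](C)C(=O)CC1=O)OCCO2
F13 | step 11 | 14-carboxy derivative of 22 (β-keto acid, C14 configuration undefined) | C=C(C)[C@H]1CC[C@@H](C)[C@@H](O[Si](C)(C)C(C)(C)C)CC[C@H](C)CC2(OCCO2)C[C@@H](C)C(=O)C1C(=O)O
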